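A direct plan would start from a finished pyridine, 5-iodo-3,4-dimethoxy-2-methylpyridine A1, which would itself take three functional-group steps from a commercial 4-pyridone.
Ring B would be annulated onto it by a palladium/norbornene ortho-alkylation–Heck cascade with a bromoalkyl enoate to give the alkylidene acetate A2; copper hydride conjugate reduction would set C5 in the ester A3; the ester would be extended through the aldehyde A4 by olefination and hydrogenation, and the nitrogen would be oxidised last.
Its weakest steps would be:
– the palladium/norbornene annulation on an iodopyridine: the ring nitrogen can bind palladium and the C–H bond to be palladated lies next to it, so the ring closure would rest on a substrate class for which this cascade has little support;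
– the conjugate reduction that sets the only stereocentre: a β,β-disubstituted enoate pressed against the C4 methoxyl, reduced late, with the face selection left to an untested match of catalyst and substrate;
– the ester → aldehyde → alkene → alkane homologation: three steps on enantioenriched material that add five carbons but no complexity, with over-reduction possible at the aldehyde stage.

**Plan of the new route** (quinoline numbering of the target throughout; ring A = N-oxide ring, ring B = carbocycle)
Feature used: C8a and C4 are both at the carbonyl oxidation level and flank C4a, and C5 is β to C8a, so ring B plus C4 is a 2-acyl-3-alkylcyclohexanone; the 4-methoxypyridine 1-oxide is the N–O counterpart of an O-methylated γ-pyranone.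
Retrosynthesis: cut N1–C2 and N1–C8a (N-oxide ← 4-methoxypyrylium ← γ-pyranone), then O1–C2 and C2–C3 (an acetyl unit), then C4a–C4 and C5–C1′ together, back to cyclohex-2-en-1-one, a Grignard reagent and methoxyacetyl chloride.
Order of rings: ring B is bought; an oxygen ring is grown on it (step 3) and becomes ring A only in the last step, so no pyridine and no tetrahydroquinoline appears before the target.
The weak steps do not arise: there is no palladium annulation on a pyridine; C5 is set in the first step on an unhindered enone by catalytic conjugate addition; the C11 side chain enters in one piece; the N–O bond arrives together with the nitrogen, so no late oxidation is needed.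

Key step: step 1

Remark: the ligand antipode named in step 1 is assumed to direct the alkyl group to the Re face of C3 of the enone; if the first run showed the opposite sense, the mirror-image ligand would be used.

**Step 1**
Reactants: 1 (5-bromopentyl)benzene; 2 cyclohex-2-en-1-one; 3 methoxyacetyl chloride
Product: 6 (2S,3R)-2-(methoxyacetyl)-3-(5-phenylpentyl)cyclohexan-1-one, via 5-phenylpentylmagnesium bromide 4 (not isolated), via bromomagnesium (3R)-3-(5-phenylpentyl)cyclohex-1-en-1-olate 5 (not isolated)
Conditions: Mg, Et2O, reflux; CuCl (5 mol%), (R)-1-[(R)-α-(dimethylamino)-2-(diphenylphosphino)benzyl]-2-(diphenylphosphino)ferrocene (6 mol%), 2, Et2O, 0 °C, slow addition of 4 (1.1 equiv); transfer into 3 (1.3 equiv), THF, −78 to 0 °C; aq. NH4Cl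
Reagents that add atoms: none
Why: The ligated alkylcopper formed from 4 by transmetalation should bind the enone as a π-complex, add oxidatively at C3 to a trivalent copper σ-alkyl enolate and reductively eliminate to forge C5–C1′ (target numbering), leaving the bromomagnesium enolate 5, whose single nucleophilic carbon is the future C4a and which attacks the acid chloride to forge C4a–C4. The closest known reaction types are the copper-catalysed enantioselective conjugate addition of primary alkyl Grignard reagents to cyclohex-2-en-1-one under ferrocenyl diphosphine ligands and the C-acylation of magnesium enolates by acid chlorides in ether. No ring is closed: ring B comes in with 2 and becomes part of the bicycle only later. C5 is set by the chiral diphosphine on copper, which should deliver the alkyl group to the Re face of C3 of 2; the second centre (future C4a, expected trans) is enolisable and is erased in step 2. The step needs 1,4- rather than 1,2-addition (copper catalysis, slow addition of 4) and acylation at carbon and at C2 rather than C6: the conjugate addition creates the C1–C2 enolate regiospecifically, it is used without equilibration, and the magnesium counter-ion in ether with inverse addition at −78 °C should favour C- over O-acylation and limit proton transfer from the product.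

**Step 2**
Reactants: 6 (2S,3R)-2-(methoxyacetyl)-3-(5-phenylpentyl)cyclohexan-1-one; 7 acetic anhydride
Product: 8 (3R)-2-(methoxyacetyl)-3-(5-phenylpentyl)cyclohex-1-en-1-yl acetate
Conditions: Ac2O (1.3 equiv), Et3N (2 equiv), DMAP (5 mol%), CH2Cl2, 0 °C to rt
Reagents that add atoms: none
Why: O-Acetylation of the chelated enol of a 2-acylcyclohexanone (enol ester formation) should occur on the ring oxygen, because the enol double bond of such diketones lies in the ring and acetyl transfer under amine/DMAP catalysis is reversible, so the tetrasubstituted endocyclic enol acetate should accumulate; C5 is not touched.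

**Step 3**
Reactants: 8 (3R)-2-(methoxyacetyl)-3-(5-phenylpentyl)cyclohex-1-en-1-yl acetate
Product: 10 (5R)-3-methoxy-2-methyl-5-(5-phenylpentyl)-5,6,7,8-tetrahydro-4H-chromen-4-one, via 2-methoxy-1-[(6R)-2-oxo-6-(5-phenylpentyl)cyclohexyl]butane-1,3-dione 9 (not isolated)
Conditions: LiN(SiMe3)2 (2.5 equiv), THF, −78 to 0 °C; AcOH (2.6 equiv); then p-TsOH·H2O (10 mol%), toluene, 80 °C
Reagents that add atoms: none
Why: Baker–Venkataraman-type O-to-C acyl migration: kinetic deprotonation at the methoxymethyl carbon (α′ to the ketone, acidified by the methoxyl and able to chelate lithium) gives an enolate that attacks the acetate carbonyl through a six-membered transition state to form C2–C3, and acid then closes the γ-pyranone by 6-exo-trig attack of the ring enol oxygen on the acetyl carbonyl and loss of water; C5 is not enolisable.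

**Step 4**
Reactants: 10 (5R)-3-methoxy-2-methyl-5-(5-phenylpentyl)-5,6,7,8-tetrahydro-4H-chromen-4-one
Product: 12 (5R)-3,4-dimethoxy-2-methyl-5-(5-phenylpentyl)-5,6,7,8-tetrahydroquinoline 1-oxide, via (5R)-3,4-dimethoxy-2-methyl-5-(5-phenylpentyl)-5,6,7,8-tetrahydrochromenylium trifluoromethanesulfonate 11 (not isolated)
Conditions: MeOTf (1.05 equiv), CH2Cl2, 0 °C to rt; evaporate; NH2OH·HCl (3 equiv), NaOAc (6 equiv), MeOH, 0 to 40 °C
Reagents that add atoms: methyl trifluoromethanesulfonate, COS(=O)(=O)C(F)(F)F; hydroxylamine hydrochloride, Cl.NO
Why: Proposed new method: O-methylation of the γ-pyranone at its carbonyl oxygen to the 4-methoxypyrylium salt 11 is standard; hydroxylamine should then add through nitrogen to an α-carbon (C2 or C8a, both leading to the same product), the 2H-pyran should open electrocyclically to a 5-(hydroxyamino)dienone, and 6-exo-trig closure of nitrogen on the freed carbonyl with loss of water and a proton should give the aromatic N-oxide, so that N1–O and the C4 methoxyl are installed without any free pyridine; the closest known reaction types are the conversion of 2,4,6-trisubstituted pyrylium salts into pyridine N-oxides by hydroxylamine and of 4-alkoxypyrylium salts into 4-alkoxypyridines by ammonia, the competing ipso attack at C4 should be slowed by its two flanking substituents (C3 methoxyl, C5 side chain), and C5, on a β-position of the cation, should keep its configuration.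

**Compound list**
1 | (5-bromopentyl)benzene | BrCCCCCc1ccccc1 | starting material
2 | cyclohex-2-en-1-one | O=C1C=CCCC1 | starting material
3 | methoxyacetyl chloride | COCC(=O)Cl | starting material
4 | 5-phenylpentylmagnesium bromide | Br[Mg]CCCCCc1ccccc1 | intermediate
5 | bromomagnesium (3R)-3-(5-phenylpentyl)cyclohex-1-en-1-olate | Br[Mg]OC1=C[C@H](CCCCCc2ccccc2)CCC1 | intermediate
6 | (2S,3R)-2-(methoxyacetyl)-3-(5-phenylpentyl)cyclohexan-1-one (largely enolised) | O=C1CCC[C@@H](CCCCCc2ccccc2)[C@@H]1C(=O)COC | intermediate
7 | acetic anhydride | CC(=O)OC(C)=O | starting material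
8 | (3R)-2-(methoxyacetyl)-3-(5-phenylpentyl)cyclohex-1-en-1-yl acetate | CC(=O)OC1=C(C(=O)COC)[C@H](CCCCCc2ccccc2)CCC1 | intermediate
9 | 2-methoxy-1-[(6R)-2-oxo-6-(5-phenylpentyl)cyclohexyl]butane-1,3-dione (enolised; the two carbons between carbonyl groups undefined) | CC(=O)C(OC)C(=O)C1C(=O)CCC[C@H]1CCCCCc1ccccc1 | intermediate
10 | (5R)-3-methoxy-2-methyl-5-(5-phenylpentyl)-5,6,7,8-tetrahydro-4H-chromen-4-one | COC1=C(C)OC2=C(C1=O)[C@H](CCCCCc1ccccc1)CCC2 | intermediate
11 | (5R)-3,4-dimethoxy-2-methyl-5-(5-phenylpentyl)-5,6,7,8-tetrahydrochromenylium trifluoromethanesulfonate | COc1c(OC)c(C)[o+]c2c1[C@H](CCCCCc1ccccc1)CCC2.[O-]S(=O)(=O)C(F)(F)F | intermediate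
12 | (5R)-3,4-dimethoxy-2-methyl-5-(5-phenylpentyl)-5,6,7,8-tetrahydroquinoline 1-oxide | COc1c(OC)c(C)[n+]([O-])c2c1[C@H](CCCCCc1ccccc1)CCC2 | target

Total step count: 4. Longest linear sequence: 4 steps (from 1 or 2 to 12).

**Steps most likely to fail**

Step 4 (proposed new method). Hydroxylamine may add at C4 with loss of methanol instead of at an α-carbon, or the cation may be deprotonated at the 2-methyl group to an anhydro base that does not open. The fallback uses known chemistry and sets out from 10: aqueous NH3 in EtOH in a sealed tube at 120 °C should give (5R)-3-methoxy-2-methyl-5-(5-phenylpentyl)-5,6,7,8-tetrahydroquinolin-4(1H)-one F1; POCl3 at 90 °C should give (5R)-4-chloro-3-methoxy-2-methyl-5-(5-phenylpentyl)-5,6,7,8-tetrahydroquinoline F2; mCPBA in CH2Cl2 should give (5R)-4-chloro-3-methoxy-2-methyl-5-(5-phenylpentyl)-5,6,7,8-tetrahydroquinoline 1-oxide F3; and NaOMe in MeOH at reflux should displace the N-oxide-activated chloride, returning to the route at 12.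

Step 1. The enolate may be acylated at oxygen, or the newly formed diketone may protonate unreacted enolate, and the long-chain Grignard reagent may give lower enantioselectivity than short ones. The fallback sets out from 5: addition of freshly distilled methoxyacetaldehyde at −78 °C (aldol trapping) should give (2R,3R)-2-(1-hydroxy-2-methoxyethyl)-3-(5-phenylpentyl)cyclohexan-1-one F4 as a carbinol mixture, and oxidation with Dess–Martin periodinane in CH2Cl2 should return to the route at 6.

Step 2. Acetylation may occur at the side-chain enol oxygen, which would send the acetyl group to C8 in step 3. The fallback sets out from 6: LiN(i-Pr)2 (2.2 equiv) in THF at −78 to 0 °C should give the dilithium dianion of 6 F5, with the second deprotonation expected at the methoxymethyl carbon; N-methoxy-N-methylacetamide and an aqueous HCl quench should then give 9, where the route is rejoined and the acid treatment of step 3 leads to 10.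

**Further compounds**
F1 | step 4 | (5R)-3-methoxy-2-methyl-5-(5-phenylpentyl)-5,6,7,8-tetrahydroquinolin-4(1H)-one | COC1=C(C)NC2=C(C1=O)[C@H](CCCCCc1ccccc1)CCC2
F2 | step 4 | (5R)-4-chloro-3-methoxy-2-methyl-5-(5-phenylpentyl)-5,6,7,8-tetrahydroquinoline | COc1c(C)nc2c(c1Cl)[C@H](CCCCCc1ccccc1)CCC2
F3 | step 4 | (5R)-4-chloro-3-methoxy-2-methyl-5-(5-phenylpentyl)-5,6,7,8-tetrahydroquinoline 1-oxide | COc1c(C)[n+]([O-])c2c(c1Cl)[C@H](CCCCCc1ccccc1)CCC2
F4 | step 1 | (2R,3R)-2-(1-hydroxy-2-methoxyethyl)-3-(5-phenylpentyl)cyclohexan-1-one | O=C1CCC[C@@H](CCCCCc2ccccc2)[C@@H]1C(O)COC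
F5 | step 2 | dilithium dianion of 6 (dienediolate) | [Li+].[Li+].COC=C([O-])C1=C([O-])CCC[C@H]1CCCCCc1ccccc1
A1 | direct plan | 5-iodo-3,4-dimethoxy-2-methylpyridine | COc1c(OC)c(C)ncc1I
A2 | direct plan | ethyl (2E)-2-(3,4-dimethoxy-2-methyl-7,8-dihydroquinolin-5(6H)-ylidene)acetate | CCOC(=O)/C=C1\CCCc2nc(C)c(OC)c(OC)c12
A3 | direct plan | ethyl 2-[(5S)-3,4-dimethoxy-2-methyl-5,6,7,8-tetrahydroquinolin-5-yl]acetate | COc1c(OC)c(C)nc2c1[C@H](CC(=O)OCC)CCC2
A4 | direct plan | 2-[(5S)-3,4-dimethoxy-2-methyl-5,6,7,8-tetrahydroquinolin-5-yl]acetaldehyde | COc1c(OC)c(C)nc2c1[C@H](CC=O)CCC2
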